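**Strategy.** Numbering: spiro C6; ring A C6–C1–C2–C3–C4–C5; ring B C6–C7–C8–C9–C10–C11; C14 exocyclic. The route rests on disconnecting C7–C8 of ring B. In one operation, anodic decarboxylation of a β-silyloxy acid releases a primary C8 radical that closes ring B 6-exo-dig onto a C6 ethynyl group and, after hydrogen capture, leaves the exocyclic C7=C14 methylene beside C8H2. The step exploits that ring B feature and the C–halogen bonds at C2, C3 (ring A) and C10, which tolerate oxidative but not reductive radical generation. The precursor is a hexanoic acid chain (C8–C11) on a ring A cyclohexane already carrying ethynyl, both bromides, the chloride and all five stereocentres.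

Key step: step 15

Remark: the 1-phenylethylamine enantiomer that pairs with the (R)-acid in the less soluble salt of step 3 is chosen by trial. The (2R,5R)-pyrrolidine of step 12 is assumed (shielding model) to deliver the (S)-bromide; if this sense proves reversed, the antipodal amine is used and nothing else changes.

Step 1
Reactants: 1 4-methylcyclohex-3-ene-1-carboxylic acid (racemic); 2 3-methylbut-2-en-1-ol
Product: 3 3-methylbut-2-en-1-yl 4-methylcyclohex-3-ene-1-carboxylate (racemic)
Conditions: DCC, DMAP (cat.), CH2Cl2, 0 °C → rt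
Reagents that add atoms: none
Why: Steglich esterification of an unhindered acid with a primary allylic alcohol; the stereocentre of 1 does not matter because it is erased by enolisation in step 2.

Step 2
Reactants: 3 3-methylbut-2-en-1-yl 4-methylcyclohex-3-ene-1-carboxylate
Product: 6 rac-4-methyl-1-(2-methylbut-3-en-2-yl)cyclohex-3-ene-1-carboxylic acid, via silyl ketene acetal 4 (not isolated), via trimethylsilyl ester 5 (not isolated)
Conditions: LDA, TMSCl, THF, −78 °C → 65 °C; then 1 M HCl
Reagents that add atoms: none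
Why: Ireland–Claisen rearrangement: the ester enolate is trapped as its silyl ketene acetal, whose [3,3] shift joins the ring α-carbon (C6) to the dimethyl-bearing allyl terminus (C11), so both quaternary carbons and the C10=C9 vinyl group arise together, with C6 racemic.

Step 3
Reactants: 6 rac-4-methyl-1-(2-methylbut-3-en-2-yl)cyclohex-3-ene-1-carboxylic acid
Product: 7 1-phenylethylammonium (R)-4-methyl-1-(2-methylbut-3-en-2-yl)cyclohex-3-ene-1-carboxylate
Conditions: 1-phenylethylamine (using the enantiomer that crystallises with the (R)-acid), acetone, crystallisation; recrystallised to constant rotation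
Reagents that add atoms: 1-phenylethylamine, CC(N)c1ccccc1
Why: Classical resolution through diastereomeric ammonium carboxylate salts; the salt that crystallises fixes C6 as R at this stage.

Step 4
Reactants: 7 1-phenylethylammonium (R)-4-methyl-1-(2-methylbut-3-en-2-yl)cyclohex-3-ene-1-carboxylate
Product: 8 [(1R)-4-methyl-1-(2-methylbut-3-en-2-yl)cyclohex-3-en-1-yl]methanol
Conditions: LiAlH4, THF, 0 °C → reflux; aq. NaOH work-up, dilute HCl wash
Reagents that add atoms: none
Why: Hydride reduction of the carboxylate salt gives the neopentyl C7 alcohol; the quaternary C6 cannot epimerise and both alkenes are inert to LiAlH4.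

Step 5
Reactants: 8 [(1R)-4-methyl-1-(2-methylbut-3-en-2-yl)cyclohex-3-en-1-yl]methanol
Product: 9 (1S,4R,6S)-6-bromo-1-methyl-4-(2-methylbut-3-en-2-yl)-2-oxabicyclo[2.2.2]octane
Conditions: NBS, CH2Cl2, −20 → 0 °C, dark
Reagents that add atoms: N-bromosuccinimide, O=C1CCC(=O)N1Br
Why: Bromoetherification of a cyclohexenyl carbinol, as in the closure of terpineol-type alcohols to 1,8-cineoles: the C7 hydroxyl is axial on C6 because the tertiary C11 group takes the equatorial site, and it opens the ring A bromonium ion at the methyl-bearing C3 (Markovnikov) from its own face, so bromine ends on C2 anti to oxygen and cis to C11 while C3–O is cis to C7; this tether is used because direct anti addition of BrCl to the conformationally biased cyclohexene would run trans-diaxially and give the opposite relation to C6, and the hindered vinyl group is too poor a nucleophile to compete.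

Step 6
Reactants: 9 (1S,4R,6S)-6-bromo-1-methyl-4-(2-methylbut-3-en-2-yl)-2-oxabicyclo[2.2.2]octane
Product: 11 3-[(1S,4R,6S)-6-bromo-1-methyl-2-oxabicyclo[2.2.2]octan-4-yl]-3-methylbutan-1-ol, via B-alkyl-9-borabicyclononane 10 (not isolated)
Conditions: 9-BBN, THF, 0 → 50 °C; then NaBO3·4H2O, H2O, rt
Reagents that add atoms: sodium perborate, [Na+].[O-]OB=O
Why: Anti-Markovnikov hydroboration–oxidation of the only alkene left (C10=C9) gives the primary C9 alcohol; the ring alkene and the C7 hydroxyl are masked in the bromo ether, and the secondary bromide tolerates the borane and the mild perborate oxidation.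

Step 7
Reactants: 11 3-[(1S,4R,6S)-6-bromo-1-methyl-2-oxabicyclo[2.2.2]octan-4-yl]-3-methylbutan-1-ol
Product: 12 3-[(1S,4R,6S)-6-bromo-1-methyl-2-oxabicyclo[2.2.2]octan-4-yl]-3-methylbutyl acetate
Conditions: Ac2O, pyridine, DMAP (cat.), CH2Cl2, 0 °C → rt
Reagents that add atoms: acetic anhydride, CC(=O)OC(C)=O
Why: Acylation of the unhindered primary alcohol protects C9–OH against the Lewis acid of step 8 and the oxidation of step 9, and the ester is shed without a step of its own in step 10.

Step 8
Reactants: 12 3-[(1S,4R,6S)-6-bromo-1-methyl-2-oxabicyclo[2.2.2]octan-4-yl]-3-methylbutyl acetate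
Product: 14 3-[(1R,3S,4S)-3-bromo-4-chloro-1-(hydroxymethyl)-4-methylcyclohexyl]-3-methylbutyl acetate, via alkyl dichloroborinate 13 (not isolated)
Conditions: BCl3, CH2Cl2, −78 → −30 °C; then H2O, NaHCO3 wash
Reagents that add atoms: boron trichloride, ClB(Cl)Cl
Why: Boron trihalide cleavage of a tertiary alkyl ether, steered by neighbouring-group participation: BCl3 binds the bridging oxygen, the tertiary C3–O bond ionises with help from the anti bromine on C2 (bromonium ion on the face cis to C11), and chloride returns to C3 from the face the oxygen has just left, delivered by the borate still tethered through C7, so C3–Cl should form with retention (cis to C7, trans to bromine), while the neopentyl C7–O bond can neither ionise nor be displaced and appears as the alcohol after hydrolysis.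

Step 9
Reactants: 14 3-[(1R,3S,4S)-3-bromo-4-chloro-1-(hydroxymethyl)-4-methylcyclohexyl]-3-methylbutyl acetate
Product: 15 3-[(1R,3S,4S)-3-bromo-4-chloro-1-formyl-4-methylcyclohexyl]-3-methylbutyl acetate
Conditions: Dess–Martin periodinane, NaHCO3, CH2Cl2, 0 °C → rt
Reagents that add atoms: none
Why: Dess–Martin oxidation converts the hindered neopentyl alcohol into the non-enolisable C7 aldehyde under buffered, non-basic conditions that leave the halides and the acetate alone.

Step 10
Reactants: 15 3-[(1R,3S,4S)-3-bromo-4-chloro-1-formyl-4-methylcyclohexyl]-3-methylbutyl acetate; 16 dimethyl (1-diazo-2-oxopropyl)phosphonate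
Product: 18 3-[(1R,3S,4S)-3-bromo-4-chloro-1-ethynyl-4-methylcyclohexyl]-3-methylbutan-1-ol, via alkynyl acetate 17 (not isolated)
Conditions: K2CO3, MeOH, 0 °C → rt
Reagents that add atoms: none
Why: Seyferth–Gilbert homologation in its Ohira–Bestmann form turns the C7 aldehyde into the C7≡C14 ethynyl group (C14 is the diazo carbon), and the same carbonate–methanol medium then methanolyses the acetate; both halogens are equatorial on the chair that keeps the C11 group equatorial, so neither has an antiperiplanar hydrogen for E2 loss under this mild base.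

Step 11
Reactants: 18 3-[(1R,3S,4S)-3-bromo-4-chloro-1-ethynyl-4-methylcyclohexyl]-3-methylbutan-1-ol
Product: 19 3-[(1R,3S,4S)-3-bromo-4-chloro-1-ethynyl-4-methylcyclohexyl]-3-methylbutanal
Conditions: Dess–Martin periodinane, NaHCO3, CH2Cl2, 0 °C → rt
Reagents that add atoms: none
Why: Dess–Martin oxidation of the primary C9 alcohol stops at the aldehyde and touches neither the alkyne nor the halides.

Step 12
Reactants: 19 3-[(1R,3S,4S)-3-bromo-4-chloro-1-ethynyl-4-methylcyclohexyl]-3-methylbutanal
Product: 20 (2S)-2-bromo-3-[(1S,3S,4S)-3-bromo-4-chloro-1-ethynyl-4-methylcyclohexyl]-3-methylbutanal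
Conditions: (2R,5R)-2,5-diphenylpyrrolidine (20 mol%), PhCO2H (20 mol%), 4,4-dibromo-2,6-di-tert-butylcyclohexa-2,5-dienone, CH2Cl2–pentane, −40 °C; cold filtration through silica, used at once
Reagents that add atoms: 4,4-dibromo-2,6-di-tert-butylcyclohexa-2,5-dienone, CC(C)(C)C1=CC(Br)(Br)C=C(C(C)(C)C)C1=O
Why: Enamine-catalysed enantioselective α-bromination of an aldehyde: the E-enamine of the C2-symmetric amine is brominated at C10 on the face not shielded by the adjacent phenyl group, so the catalyst sets C10 (S), and the neopentyl position of C10–H slows enolisation of the product until it is consumed in step 13.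

Step 13
Reactants: 20 (2S)-2-bromo-3-[(1S,3S,4S)-3-bromo-4-chloro-1-ethynyl-4-methylcyclohexyl]-3-methylbutanal; 21 tert-butyl acetate
Product: 23 tert-butyl (3R,4S)-4-bromo-5-[(1S,3S,4S)-3-bromo-4-chloro-1-ethynyl-4-methylcyclohexyl]-3-hydroxy-5-methylhexanoate, via lithium ester enolate 22 (not isolated)
Conditions: LDA, THF, −78 °C; then 20, −78 °C; AcOH quench at −78 °C
Reagents that add atoms: none
Why: Acetate aldol addition of a lithium ester enolate to an α-bromo aldehyde: in the Cornforth arrangement the C10–Br bond lies anti to the carbonyl and the enolate enters anti to the tertiary C11 group, which gives the anti bromohydrin and sets C9 (R) from C10 by 1,2-induction, while the cold acidic quench keeps the alkoxide from closing to an epoxide.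

Step 14
Reactants: 23 tert-butyl (3R,4S)-4-bromo-5-[(1S,3S,4S)-3-bromo-4-chloro-1-ethynyl-4-methylcyclohexyl]-3-hydroxy-5-methylhexanoate
Product: 26 (3R,4S)-4-bromo-5-[(1S,3S,4S)-3-bromo-4-chloro-1-ethynyl-4-methylcyclohexyl]-3-[(tert-butyldimethylsilyl)oxy]-5-methylhexanoic acid, via silyl ether tert-butyl ester 24 (not isolated), via bis-silyl ester 25 (not isolated)
Conditions: TBSOTf (3 equiv), 2,6-lutidine, CH2Cl2, 0 °C → rt; then THF–H2O–AcOH, rt
Reagents that add atoms: tert-butyldimethylsilyl triflate, CC(C)(C)[Si](C)(C)OS(=O)(=O)C(F)(F)F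
Why: Silyl triflate silylation of the C9 hydroxyl is followed in the same flask by the known silyl-triflate dealkylation of the tert-butyl ester (loss of isobutene) to the silyl ester, which alone is hydrolysed by the mild aqueous acid, and no free C9 alkoxide is ever formed beside the C10 bromide.

Step 15
Reactants: 26 (3R,4S)-4-bromo-5-[(1S,3S,4S)-3-bromo-4-chloro-1-ethynyl-4-methylcyclohexyl]-3-[(tert-butyldimethylsilyl)oxy]-5-methylhexanoic acid
Product: 27 tert-butyl{[(2S,3S,6S,9R,10S)-2,10-dibromo-3-chloro-3,11,11-trimethyl-7-methylidenespiro[5.5]undecan-9-yl]oxy}dimethylsilane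
Conditions: Pt anode, Pt cathode, undivided cell, MeOH, NaOMe (10 mol%), 0.02 M, constant current at low current density, 10–15 °C
Reagents that add atoms: none
Why: One-electron oxidation of the carboxylate of 26 at the platinum anode and loss of CO2 give the primary C8 radical, which is not oxidised further because its only heteroatom neighbour, the silyloxy group, sits one carbon away on C9; it adds to the internal alkyne carbon C7, and the resulting σ-vinyl radical at C14 abstracts hydrogen from methanol to leave the C7=C14 methylene. The closest known reaction type is Kolbe electrolysis run as a radical cyclisation onto a tethered π bond, established for five-membered closures and used here for the six-membered homologue. Ring B is closed in the 6-exo-dig mode (C8 onto C7), the 7-endo attack on C14 being out of reach of the tether C9–C10–C11–C6, whose gem-dimethyl C11 and quaternary C6 compress the chain and speed the closure. No stereocentre is created, and C2, C3, C6, C9 and C10 pass through untouched. The step needs chemoselective radical generation beside two secondary C–Br bonds and a tertiary C–Cl bond, and the anode secures it because it discharges only the carboxylate, whereas stannanes or SmI2 (divalent samarium) would reduce the halides. Moderate dilution and low current density keep the stationary radical concentration small so that cyclisation can outrun Kolbe dimerisation.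

Step 16
Reactants: 27 tert-butyl{[(2S,3S,6S,9R,10S)-2,10-dibromo-3-chloro-3,11,11-trimethyl-7-methylidenespiro[5.5]undecan-9-yl]oxy}dimethylsilane
Product: 28 (2S,3S,6S,9R,10S)-2,10-dibromo-3-chloro-3,11,11-trimethyl-7-methylidenespiro[5.5]undecan-9-ol (target)
Conditions: HF·pyridine, pyridine, THF, 0 °C → rt
Reagents that add atoms: none
Why: Fluoride-mediated desilylation under buffered, weakly acidic conditions frees the C9 hydroxyl without exposing the tertiary chloride to base or the exocyclic alkene to strong acid, and the cis bromohydrin of ring B cannot reach the anti geometry needed for epoxide closure.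

**Compound list**

1 | 4-methylcyclohex-3-ene-1-carboxylic acid (racemic) | CC1=CCC(CC1)C(=O)O | starting material
2 | 3-methylbut-2-en-1-ol (prenol) | CC(C)=CCO | starting material
3 | 3-methylbut-2-en-1-yl 4-methylcyclohex-3-ene-1-carboxylate (racemic) | CC1=CCC(CC1)C(=O)OCC=C(C)C | intermediate
4 | silyl ketene acetal, trimethyl{[(4-methylcyclohex-3-en-1-ylidene)(3-methylbut-2-en-1-yloxy)methyl]oxy}silane | CC1=CCC(CC1)=C(O[Si](C)(C)C)OCC=C(C)C | intermediate
5 | trimethylsilyl 4-methyl-1-(2-methylbut-3-en-2-yl)cyclohex-3-ene-1-carboxylate (racemic) | C=CC(C)(C)C1(CCC(C)=CC1)C(=O)O[Si](C)(C)C | intermediate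
6 | rac-4-methyl-1-(2-methylbut-3-en-2-yl)cyclohex-3-ene-1-carboxylic acid | C=CC(C)(C)C1(CCC(C)=CC1)C(=O)O | intermediate
7 | 1-phenylethylammonium (R)-4-methyl-1-(2-methylbut-3-en-2-yl)cyclohex-3-ene-1-carboxylate (the amine, a single enantiomer, is drawn without stereodescriptors throughout) | C=CC(C)(C)[C@@]1(C(=O)[O-])CCC(C)=CC1.CC([NH3+])c1ccccc1 | intermediate
8 | [(1R)-4-methyl-1-(2-methylbut-3-en-2-yl)cyclohex-3-en-1-yl]methanol | C=CC(C)(C)[C@@]1(CO)CCC(C)=CC1 | intermediate
9 | (1S,4R,6S)-6-bromo-1-methyl-4-(2-methylbut-3-en-2-yl)-2-oxabicyclo[2.2.2]octane (ether oxygen on C3 and C7; Br on C2 anti to oxygen) | C=CC(C)(C)[C@]12CC[C@](C)(OC1)[C@@H](Br)C2 | intermediate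
10 | 9-{3-[(1S,4R,6S)-6-bromo-1-methyl-2-oxabicyclo[2.2.2]octan-4-yl]-3-methylbutyl}-9-borabicyclo[3.3.1]nonane | CC(C)(CCB1C2CCCC1CCC2)[C@]34CC[C@](C)(OC3)[C@@H](Br)C4 | intermediate
11 | 3-[(1S,4R,6S)-6-bromo-1-methyl-2-oxabicyclo[2.2.2]octan-4-yl]-3-methylbutan-1-ol | OCCC(C)(C)[C@]12CC[C@](C)(OC1)[C@@H](Br)C2 | intermediate
12 | 3-[(1S,4R,6S)-6-bromo-1-methyl-2-oxabicyclo[2.2.2]octan-4-yl]-3-methylbutyl acetate | CC(=O)OCCC(C)(C)[C@]12CC[C@](C)(OC1)[C@@H](Br)C2 | intermediate
13 | 3-[(1R,3S,4S)-3-bromo-4-chloro-1-{[(dichloroboranyl)oxy]methyl}-4-methylcyclohexyl]-3-methylbutyl acetate | CC(=O)OCCC(C)(C)[C@@]1(COB(Cl)Cl)CC[C@](C)(Cl)[C@@H](Br)C1 | intermediate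
14 | 3-[(1R,3S,4S)-3-bromo-4-chloro-1-(hydroxymethyl)-4-methylcyclohexyl]-3-methylbutyl acetate | CC(=O)OCCC(C)(C)[C@@]1(CO)CC[C@](C)(Cl)[C@@H](Br)C1 | intermediate
15 | 3-[(1R,3S,4S)-3-bromo-4-chloro-1-formyl-4-methylcyclohexyl]-3-methylbutyl acetate | CC(=O)OCCC(C)(C)[C@@]1(C=O)CC[C@](C)(Cl)[C@@H](Br)C1 | intermediate
16 | dimethyl (1-diazo-2-oxopropyl)phosphonate | COP(=O)(OC)C(=[N+]=[N-])C(C)=O | starting material
17 | 3-[(1R,3S,4S)-3-bromo-4-chloro-1-ethynyl-4-methylcyclohexyl]-3-methylbutyl acetate | CC(=O)OCCC(C)(C)[C@@]1(C#C)CC[C@](C)(Cl)[C@@H](Br)C1 | intermediate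
18 | 3-[(1R,3S,4S)-3-bromo-4-chloro-1-ethynyl-4-methylcyclohexyl]-3-methylbutan-1-ol | OCCC(C)(C)[C@@]1(C#C)CC[C@](C)(Cl)[C@@H](Br)C1 | intermediate
19 | 3-[(1R,3S,4S)-3-bromo-4-chloro-1-ethynyl-4-methylcyclohexyl]-3-methylbutanal | O=CCC(C)(C)[C@@]1(C#C)CC[C@](C)(Cl)[C@@H](Br)C1 | intermediate
20 | (2S)-2-bromo-3-[(1S,3S,4S)-3-bromo-4-chloro-1-ethynyl-4-methylcyclohexyl]-3-methylbutanal (ring C1 descriptor changes from R to S by CIP priority only) | O=C[C@@H](Br)C(C)(C)[C@@]1(C#C)CC[C@](C)(Cl)[C@@H](Br)C1 | intermediate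
21 | tert-butyl acetate | CC(=O)OC(C)(C)C | starting material
22 | lithium 1-(tert-butoxy)ethen-1-olate | [Li+].C=C([O-])OC(C)(C)C | intermediate
23 | tert-butyl (3R,4S)-4-bromo-5-[(1S,3S,4S)-3-bromo-4-chloro-1-ethynyl-4-methylcyclohexyl]-3-hydroxy-5-methylhexanoate | CC(C)(C)OC(=O)C[C@@H](O)[C@@H](Br)C(C)(C)[C@@]1(C#C)CC[C@](C)(Cl)[C@@H](Br)C1 | intermediate
24 | tert-butyl (3R,4S)-4-bromo-5-[(1S,3S,4S)-3-bromo-4-chloro-1-ethynyl-4-methylcyclohexyl]-3-[(tert-butyldimethylsilyl)oxy]-5-methylhexanoate | CC(C)(C)OC(=O)C[C@@H](O[Si](C)(C)C(C)(C)C)[C@@H](Br)C(C)(C)[C@@]1(C#C)CC[C@](C)(Cl)[C@@H](Br)C1 | intermediate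
25 | tert-butyldimethylsilyl (3R,4S)-4-bromo-5-[(1S,3S,4S)-3-bromo-4-chloro-1-ethynyl-4-methylcyclohexyl]-3-[(tert-butyldimethylsilyl)oxy]-5-methylhexanoate | CC(C)(C)[Si](C)(C)OC(=O)C[C@@H](O[Si](C)(C)C(C)(C)C)[C@@H](Br)C(C)(C)[C@@]1(C#C)CC[C@](C)(Cl)[C@@H](Br)C1 | intermediate
26 | (3R,4S)-4-bromo-5-[(1S,3S,4S)-3-bromo-4-chloro-1-ethynyl-4-methylcyclohexyl]-3-[(tert-butyldimethylsilyl)oxy]-5-methylhexanoic acid | OC(=O)C[C@@H](O[Si](C)(C)C(C)(C)C)[C@@H](Br)C(C)(C)[C@@]1(C#C)CC[C@](C)(Cl)[C@@H](Br)C1 | intermediate
27 | tert-butyl{[(2S,3S,6S,9R,10S)-2,10-dibromo-3-chloro-3,11,11-trimethyl-7-methylidenespiro[5.5]undecan-9-yl]oxy}dimethylsilane | C=C1C[C@@H](O[Si](C)(C)C(C)(C)C)[C@@H](Br)C(C)(C)[C@]12CC[C@](C)(Cl)[C@@H](Br)C2 | intermediate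
28 | (2S,3S,6S,9R,10S)-2,10-dibromo-3-chloro-3,11,11-trimethyl-7-methylidenespiro[5.5]undecan-9-ol | C=C1C[C@@H](O)[C@@H](Br)C(C)(C)[C@]12CC[C@](C)(Cl)[C@@H](Br)C2 | target

Total step count: 16. Longest linear sequence: 16 steps (from 1 to 28).

**Steps most likely to fail**

Step 15. The 6-exo closure is slower than the usual five-membered anodic cyclisations, so the C8 radical may instead couple with a second radical in the crowded layer at the electrode, take hydrogen before it has closed, or be oxidised further and captured by solvent. Fallback: from 26, DCC-mediated coupling with 1-hydroxypyridine-2(1H)-thione in the dark should give the 2-thioxopyridin-1(2H)-yl ester F1. Irradiation with visible light in dilute benzene, with tert-butyl thiol added slowly (Barton decarboxylation run as a radical cyclisation), generates the same C8 radical in homogeneous solution at a concentration set by the light flux. The thiol serves the vinyl radical as hydrogen donor, no stannane is present so the three halides stay, and the product is 27.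

Step 8. The β-bromo ether may ionise sluggishly, chloride may enter at C2 with bromine shifting to C3 through the bromonium ion, or the cation may lose a proton to give alkenes. Fallback: from 12, zinc dust in AcOH–THF should remove bromine and the ether oxygen by reductive β-elimination and give 3-[(1R)-1-(hydroxymethyl)-4-methylcyclohex-3-en-1-yl]-3-methylbutyl acetate F2. TIPSOTf and 2,6-lutidine then give the triisopropylsilyl ether F3. NBS with ClTi(OiPr)3 in hexane adds bromine and chlorine anti and Markovnikov across C2=C3 in one intermolecular step. The (2S,3S) bromochloride F4 is separated by chromatography from its (2R,3R) diastereomer; the bulky axial silyloxymethyl group is counted on to hinder bromonium formation on its own face, and this fallback pays with that separation. HF·pyridine then removes the silyl group and the route is rejoined at 14.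

Step 12. Enamine formation at an aldehyde flanked by two quaternary carbons may be slow, an uncatalysed background bromination may erode enantiocontrol, and C10 may epimerise by enolisation during handling. Fallback: from 19, NaClO2/NaH2PO4/2-methylbut-2-ene should give 3-[(1R,3S,4S)-3-bromo-4-chloro-1-ethynyl-4-methylcyclohexyl]-3-methylbutanoic acid F5. PivCl, Et3N, LiCl and (S)-4-benzyloxazolidin-2-one give the N-acyl oxazolidinone F6. Bu2BOTf and iPr2NEt, then NBS at −78 °C, brominate the Z boron enolate on the face away from the benzyl group to give the (S)-bromo imide F7. LiBH4–MeOH in Et2O at 0 °C releases the bromo alcohol F8, and Dess–Martin oxidation returns to 20 as a freshly made sample of defined configuration.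

**Further compounds**

F1 | step 15 | 2-thioxopyridin-1(2H)-yl (3R,4S)-4-bromo-5-[(1S,3S,4S)-3-bromo-4-chloro-1-ethynyl-4-methylcyclohexyl]-3-[(tert-butyldimethylsilyl)oxy]-5-methylhexanoate | S=c1ccccn1OC(=O)C[C@@H](O[Si](C)(C)C(C)(C)C)[C@@H](Br)C(C)(C)[C@@]1(C#C)CC[C@](C)(Cl)[C@@H](Br)C1
F2 | step 8 | 3-[(1R)-1-(hydroxymethyl)-4-methylcyclohex-3-en-1-yl]-3-methylbutyl acetate | CC(=O)OCCC(C)(C)[C@@]1(CO)CCC(C)=CC1
F3 | step 8 | 3-methyl-3-[(1R)-4-methyl-1-({[tri(propan-2-yl)silyl]oxy}methyl)cyclohex-3-en-1-yl]butyl acetate | CC(=O)OCCC(C)(C)[C@@]1(CO[Si](C(C)C)(C(C)C)C(C)C)CCC(C)=CC1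
F4 | step 8 | 3-[(1R,3S,4S)-3-bromo-4-chloro-4-methyl-1-({[tri(propan-2-yl)silyl]oxy}methyl)cyclohexyl]-3-methylbutyl acetate | CC(=O)OCCC(C)(C)[C@@]1(CO[Si](C(C)C)(C(C)C)C(C)C)CC[C@](C)(Cl)[C@@H](Br)C1
F5 | step 12 | 3-[(1R,3S,4S)-3-bromo-4-chloro-1-ethynyl-4-methylcyclohexyl]-3-methylbutanoic acid | OC(=O)CC(C)(C)[C@@]1(C#C)CC[C@](C)(Cl)[C@@H](Br)C1
F6 | step 12 | (4S)-4-benzyl-3-{3-[(1R,3S,4S)-3-bromo-4-chloro-1-ethynyl-4-methylcyclohexyl]-3-methylbutanoyl}-1,3-oxazolidin-2-one | O=C(CC(C)(C)[C@@]1(C#C)CC[C@](C)(Cl)[C@@H](Br)C1)N1[C@@H](Cc2ccccc2)COC1=O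
F7 | step 12 | (4S)-4-benzyl-3-{(2S)-2-bromo-3-[(1S,3S,4S)-3-bromo-4-chloro-1-ethynyl-4-methylcyclohexyl]-3-methylbutanoyl}-1,3-oxazolidin-2-one | O=C([C@@H](Br)C(C)(C)[C@@]1(C#C)CC[C@](C)(Cl)[C@@H](Br)C1)N1[C@@H](Cc2ccccc2)COC1=O
F8 | step 12 | (2S)-2-bromo-3-[(1S,3S,4S)-3-bromo-4-chloro-1-ethynyl-4-methylcyclohexyl]-3-methylbutan-1-ol | OC[C@@H](Br)C(C)(C)[C@@]1(C#C)CC[C@](C)(Cl)[C@@H](Br)C1
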